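**Retrosynthetic overview**
1. Target ⇐ desilylation, double angeloylation and hydroxyl-directed epoxidation of cycloheptene diol 15 (C2–OH carried as a silyl ether).
2. Seven-membered ring (formed last) ⇐ ring-closing metathesis of diene 14; the C10 vinyl carbinol and C6 methallyl carbinol come from the two ends of a cis-fused γ-lactone (C10 = lactone C=O, C6 = lactone CH2O).
3. Cyclopentane (formed second) ⇐ intramolecular aldol of the C2 acetyl group onto the C4 isopropyl ketone of 1,4-diketone 7, then hydroxyl-directed reduction of C2=O.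
4. Key disconnection: the C4–C5 bond of the 1,4-diketone ⇐ isobutyraldehyde as an isobutyryl anion (Breslow intermediate) adding to 2-acetylbutenolide 4 in an enantioselective Stetter reaction; anti C-methylation then sets the C1 quaternary centre.
5. Ring order: lactone template (from 1) → cyclopentane → cycloheptene → epoxide.

Assumption: carbon labels C1–C10 are the daucane locants of the target (C1 = methyl-bearing ring-fusion carbon, C2 = CHOH and C4 = isopropyl carbinol of the five-membered ring, C5 = ring-fusion CH, C6 and C10 = ester-bearing carbons, C8/C9 = epoxide carbons); β is the face of the C1 methyl group; commercial reagents that donate atoms are named with SMILES in their step and are not numbered.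

**Route**

Step 1
Reactants: 1 α-acetyl-γ-butyrolactone
Product: 4 3-acetylfuran-2(5H)-one, via selenide 2 (not isolated), via selenoxide 3 (not isolated)
Conditions: PhSeCl, pyridine, CH2Cl2, 0 °C; then 30% H2O2, 0 °C to rt; crude 4 used at once
Reagents that add atoms: none
Why: α-Selenenylation of the β-keto lactone followed by selenoxide syn-elimination, which can only run towards the ring CH2, gives the doubly activated butenolide without forming a stereocentre.

Step 2
Reactants: 4 3-acetylfuran-2(5H)-one; 5 isobutyraldehyde
Product: 6 (3R,4S)-3-acetyl-4-(2-methylpropanoyl)oxolan-2-one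
Conditions: 5 (2 equiv), cis-2-(pentafluorophenyl)-5a,10b-dihydro-4H,6H-indeno[2,1-b][1,2,4]triazolo[4,3-d][1,4]oxazin-2-ium tetrafluoroborate (15 mol%, one enantiomer, chosen for the required face), i-Pr2NEt (15 mol%), catechol (15 mol%), toluene, 0 °C
Reagents that add atoms: none
Why: Proposed new method: the chiral triazolylidene turns isobutyraldehyde into its Breslow intermediate (an isobutyryl anion equivalent), which adds to the β-carbon of 4 (activated by both carbonyls) on the face left open by the aminoindane backbone and so sets C5 (the catalyst enantiomer that leads to 6 is assigned by a test reaction); the closest known chemistry is the enantioselective intermolecular Stetter reaction of enolisable aldehydes with nitroalkenes and of glyoxamides with alkylidene malonates.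

Step 3
Reactants: 6 (3R,4S)-3-acetyl-4-(2-methylpropanoyl)oxolan-2-one
Product: 7 (3S,4S)-3-acetyl-3-methyl-4-(2-methylpropanoyl)oxolan-2-one
Conditions: MeI, K2CO3, acetone, 0 °C to rt
Reagents that add atoms: iodomethane, CI
Why: C-Alkylation of the β-keto lactone enolate, in which MeI enters anti to the C5 isobutyryl group, so the C1 quaternary centre carries acetyl cis to isobutyryl.

Step 4
Reactants: 7 (3S,4S)-3-acetyl-3-methyl-4-(2-methylpropanoyl)oxolan-2-one
Product: 8 cis-fused keto lactone (C2 ketone and C4 tertiary alcohol)
Conditions: TiCl4, i-Pr2NEt, CH2Cl2, −78 to −40 °C; aq. NH4Cl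
Reagents that add atoms: none
Why: TiCl4 chelates the acetyl and lactone carbonyls so that only the methyl ketone is enolised (soft enolisation) and its titanium enolate closes the cyclopentane by intramolecular aldol addition (5-exo) to the isopropyl ketone, with isopropyl on the convex face of the emerging cis-bicyclo[3.3.0]octane and the C4 hydroxyl on the lactone (α) face.

Step 5
Reactants: 8 cis-fused keto lactone
Product: 9 lactone diol (C2–OH β)
Conditions: Me4NBH(OAc)3, MeCN/AcOH (1:1), −30 °C
Reagents that add atoms: none
Why: Evans–Saksena hydroxyl-directed reduction, in which the C4 alkoxy(diacetoxy)borohydride delivers hydride to the α face of the C2 ketone, giving the trans-1,3-diol with C2–OH cis to the C1 methyl.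

Step 6
Reactants: 9 lactone diol
Product: 10 C2 tert-butyldimethylsilyl ether
Conditions: TBSOTf, 2,6-lutidine, CH2Cl2, −78 to −40 °C
Reagents that add atoms: tert-butyldimethylsilyl trifluoromethanesulfonate, CC(C)(C)[Si](C)(C)OS(=O)(=O)C(F)(F)F
Why: Silyl ether formation that is selective for the secondary alcohol over the hindered tertiary C4 alcohol; no stereocentre changes.

Step 7
Reactants: 10 C2 tert-butyldimethylsilyl ether
Product: 12 C10 vinyl carbinol with C6 primary alcohol, via lactol 11 (not isolated)
Conditions: i-Bu2AlH (2.3 equiv), CH2Cl2, −78 °C; then CH2=CHMgBr (5 equiv), THF, −78 to 0 °C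
Reagents that add atoms: vinylmagnesium bromide, C=C[Mg]Br
Why: Lactone-to-lactol reduction followed by Grignard 1,2-addition to the ring-opened aldehyde, where magnesium bridges the C6 alkoxide and the aldehyde oxygen in a lactol-like chelate and vinyl attacks its convex face to give the C10 configuration of the target.

Step 8
Reactants: 12 C10 vinyl carbinol with C6 primary alcohol
Product: 13 C6 aldehyde (rests mainly as its lactol with the C10 hydroxyl)
Conditions: TEMPO (20 mol%), PhI(OAc)2 (1.1 equiv), CH2Cl2, rt
Reagents that add atoms: none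
Why: Oxoammonium (TEMPO) oxidation is selective for the primary alcohol over the hindered secondary allylic and tertiary alcohols, and one equivalent of oxidant stops at the lactol stage.

Step 9
Reactants: 13 C6 aldehyde
Product: 14 diene triol
Conditions: In powder, 3-bromo-2-methylprop-1-ene, THF/H2O (1:1), rt
Reagents that add atoms: 3-bromo-2-methylprop-1-ene, CC(=C)CBr
Why: Barbier-type indium allylation in water, in which indium bridges the free C4 hydroxyl and the aldehyde oxygen (β-hydroxy aldehyde chelate) and methallyl adds to the exposed face next to H-5, giving the 1,3-anti C4/C6 diol (C6–OH β).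

Step 10
Reactants: 14 diene triol
Product: 15 cycloheptene diol
Conditions: second-generation Grubbs catalyst RuCl2(=CHPh)(PCy3)(H2IMes) (10 mol%), 1,4-benzoquinone (10 mol%), CH2Cl2 (2 mM), 40 °C
Reagents that add atoms: none
Why: Ring-closing metathesis between the vinyl group and the 1,1-disubstituted alkene, held cis on the cyclopentane, closes the seven-membered ring with the C8=C9 trisubstituted alkene and fixes the cis ring fusion already set at C1/C5.

Step 11
Reactants: 15 cycloheptene diol
Product: 16 epoxy diol
Conditions: VO(acac)2 (5 mol%), t-BuOOH (1.5 equiv), CH2Cl2, 0 °C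
Reagents that add atoms: tert-butyl hydroperoxide, CC(C)(C)OO
Why: Vanadium-catalysed hydroxyl-directed epoxidation, in which the allylic C10 alkoxide delivers oxygen syn to itself, giving the 8α,9α-epoxide.

Step 12
Reactants: 16 epoxy diol
Product: 17 bis-angelate C2 silyl ether
Conditions: angelic acid, 2,4,6-Cl3C6H2COCl, Et3N, toluene, rt, 2 h; then 16, 80 °C
Reagents that add atoms: angelic acid, C/C=C(/C)C(=O)O
Why: Yamaguchi mixed-anhydride esterification without a nucleophilic catalyst acylates both secondary alcohols while avoiding Z-to-E isomerisation, and the tertiary C4 alcohol is inert.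

Step 13
Reactants: 17 bis-angelate C2 silyl ether
Product: 18 CNP0265715.3
Conditions: Bu4NF, AcOH (1:1), THF, 0 °C to rt
Reagents that add atoms: none
Why: Fluoride-mediated desilylation, buffered with acetic acid to suppress acyl migration and epoxide opening, frees the C2 hydroxyl without touching any stereocentre.

**Compound list**
1 | α-acetyl-γ-butyrolactone (3-acetyloxolan-2-one, racemic) | CC(=O)C1CCOC1=O | starting material
2 | 3-acetyl-3-(phenylselanyl)oxolan-2-one | CC(=O)C1([Se]c2ccccc2)CCOC1=O | intermediate
3 | 3-acetyl-3-(phenylseleninyl)oxolan-2-one | CC(=O)C1(CCOC1=O)[Se](=O)c1ccccc1 | intermediate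
4 | 3-acetylfuran-2(5H)-one | CC(=O)C1=CCOC1=O | intermediate
5 | isobutyraldehyde (2-methylpropanal) | CC(C)C=O | starting material
6 | (3R,4S)-3-acetyl-4-(2-methylpropanoyl)oxolan-2-one (trans; C3 is epimerisable and is reset in step 3) | O=C1OC[C@@H](C(=O)C(C)C)[C@@H]1C(C)=O | intermediate
7 | (3S,4S)-3-acetyl-3-methyl-4-(2-methylpropanoyl)oxolan-2-one (acetyl cis to isobutyryl) | O=C1OC[C@@H](C(=O)C(C)C)[C@@]1(C)C(C)=O | intermediate
8 | 4-hydroxy-6a-methyl-4-(propan-2-yl)tetrahydro-1H-cyclopenta[c]furan-1,6(6aH)-dione; cis-fused, with 3a-H, 6a-CH3 and isopropyl on the β face and 4-OH on the lactone (α) face | O=C1OC[C@H]2[C@](O)(C(C)C)CC(=O)[C@@]12C | intermediate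
9 | 4,6-dihydroxy-6a-methyl-4-(propan-2-yl)hexahydro-1H-cyclopenta[c]furan-1-one; as 8 with 6-OH β (trans to 4-OH, cis to 6a-CH3) | O=C1OC[C@H]2[C@](O)(C(C)C)C[C@H](O)[C@@]12C | intermediate
10 | 6-O-tert-butyldimethylsilyl ether of 9 | O=C1OC[C@H]2[C@](O)(C(C)C)C[C@H](O[Si](C)(C)C(C)(C)C)[C@@]12C | intermediate
11 | lactol of 10 (1-hydroxy in place of 1-oxo; anomer mixture) | OC1OC[C@H]2[C@](O)(C(C)C)C[C@H](O[Si](C)(C)C(C)(C)C)[C@@]12C | intermediate
12 | cyclopentane C1(CH3)[CH(OH)CH=CH2]–C2H(OTBS)–C3H2–C4(OH)(i-Pr)–C5H(CH2OH); ring centres as in 10, C10 carbinol as in the target | OC[C@H]1[C@](O)(C(C)C)C[C@H](O[Si](C)(C)C(C)(C)C)[C@@]1(C)[C@@H](O)C=C | intermediate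
13 | as 12 with CHO in place of CH2OH on C5 (rests mainly as the five-membered lactol with the C10 hydroxyl) | O=C[C@H]1[C@](O)(C(C)C)C[C@H](O[Si](C)(C)C(C)(C)C)[C@@]1(C)[C@@H](O)C=C | intermediate
14 | as 12 with CH(OH)CH2C(CH3)=CH2 on C5; C6 and C10 carbinols as in the target | O[C@@H](CC(C)=C)[C@H]1[C@](O)(C(C)C)C[C@H](O[Si](C)(C)C(C)(C)C)[C@@]1(C)[C@@H](O)C=C | intermediate
15 | cis-fused bicyclo[5.3.0]dec-8-ene (daucane locants): 1β-CH3, 2β-OTBS, 4α-OH, 4β-isopropyl, 5β-H, 6β-OH, 10α-OH, C8=C9 with CH3 on C8 | O[C@H]1CC(C)=C[C@H](O)[C@@]2(C)[C@@H]1[C@](O)(C(C)C)C[C@@H]2O[Si](C)(C)C(C)(C)C | intermediate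
16 | 8α,9α-epoxide of 15 | O[C@H]1C[C@]2(C)O[C@@H]2[C@H](O)[C@@]2(C)[C@@H]1[C@](O)(C(C)C)C[C@@H]2O[Si](C)(C)C(C)(C)C | intermediate
17 | 6,10-di-O-angeloyl derivative of 16 (C2 silyl ether of the target) | C/C=C(/C)C(=O)O[C@H]1C[C@]2(C)O[C@@H]2[C@H](OC(=O)/C(C)=C\C)[C@@]2(C)[C@@H]1[C@](O)(C(C)C)C[C@@H]2O[Si](C)(C)C(C)(C)C | intermediate
18 | CNP0265715.3: 6β,10α-bis(angeloyloxy)-8α,9α-epoxy-2β,4α-dihydroxy cis-fused daucane | C/C=C(/C)C(=O)O[C@H]1C[C@]2(C)O[C@@H]2[C@H](OC(=O)/C(C)=C\C)[C@@]2(C)[C@@H]1[C@](O)(C(C)C)C[C@@H]2O | target

**Step count and risks**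
Total step count: 13. Longest linear sequence: 13 steps (1 to 18; the route is fully linear).

Three steps most likely to fail:

1. Step 2 (enantioselective Stetter reaction). An α-branched aldehyde is a slow Stetter partner, and 4 can be deprotonated at its γ-position to a furanolate, so low turnover or low ee is possible. The fallback uses a nitronate instead of the Breslow intermediate as the isobutyryl anion equivalent. It sets out from 4: conjugate addition of 2-methyl-1-nitropropane under a bifunctional cinchona-alkaloid thiourea catalyst (toluene, −20 °C) gives 3-acetyl-4-(2-methyl-1-nitropropyl)oxolan-2-one F1 with the C5 configuration of 6. Methylation with MeI and K2CO3, as in step 3, gives 3-acetyl-3-methyl-4-(2-methyl-1-nitropropyl)oxolan-2-one F2. A buffered reductive Nef reaction (aqueous TiCl3, NH4OAc, THF) converts the secondary nitro group into the ketone and comes back to the route at 7.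

2. Step 7 (facial selectivity of vinyl addition at C10). The chelate model and one Felkin-type model predict the desired epimer, but a second Felkin arrangement predicts the other. The fallback sets C10 by reagent-controlled ketone reduction instead of substrate-controlled C–C addition. It sets out from 10: a single addition of vinyllithium at −78 °C (the lithium hemiketal resists a second addition) gives the hydroxy vinyl ketone F3, which is in equilibrium with its cyclic hemiketal. Reduction with BH3·SMe2 and the 2-methyl-CBS-oxazaborolidine enantiomer that treats the quaternary C1 as the large group (predicted to be the R catalyst) gives the C10 carbinol and comes back to the route at 12.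

3. Step 12 (double angeloylation). Both alcohols are hindered and the angeloyl group can drift from Z to E at 80 °C, so incomplete acylation at C10 or tiglate contamination is possible. The fallback builds the angelate double bonds after acylation. It sets out from 16: esterification of both alcohols with 2-[bis(2,2,2-trifluoroethoxy)phosphoryl]propanoic acid (DCC, DMAP, CH2Cl2) gives the 6,10-bis(phosphonopropanoate) F4. Still–Gennari olefination with acetaldehyde (KN(SiMe3)2, 18-crown-6, THF, −78 °C) forms both (Z)-2-methylbut-2-enoates and comes back to the route at 17.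

Further compounds
F1 | step 2 | 3-acetyl-4-(2-methyl-1-nitropropyl)oxolan-2-one (ring C4 as in 6; nitro-bearing carbon unassigned) | O=C1OC[C@@H](C(C(C)C)[N+](=O)[O-])[C@@H]1C(C)=O
F2 | step 2 | 3-acetyl-3-methyl-4-(2-methyl-1-nitropropyl)oxolan-2-one (ring centres as in 7) | O=C1OC[C@@H](C(C(C)C)[N+](=O)[O-])[C@@]1(C)C(C)=O
F3 | step 7 | hydroxy vinyl ketone: as 12 with C(=O)CH=CH2 in place of CH(OH)CH=CH2 on C1 | OC[C@H]1[C@](O)(C(C)C)C[C@H](O[Si](C)(C)C(C)(C)C)[C@@]1(C)C(=O)C=C
F4 | step 12 | 6,10-bis-O-{2-[bis(2,2,2-trifluoroethoxy)phosphoryl]propanoyl} derivative of 16 | CC(C(=O)O[C@H]1C[C@]2(C)O[C@@H]2[C@H](OC(=O)C(C)P(=O)(OCC(F)(F)F)OCC(F)(F)F)[C@@]2(C)[C@@H]1[C@](O)(C(C)C)C[C@@H]2O[Si](C)(C)C(C)(C)C)P(=O)(OCC(F)(F)F)OCC(F)(F)F
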